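**Plan**

1. Retrosynthesis: remove the C8 methacrylate and the C2=C3 unsaturation, then take C10 out from between the ring oxygen and C9 (O–C10 and C9–C10 bonds). This turns the nine-membered oxacycle (O, C3–C10) into an eight-membered cyclic acetal (O, C3–C9) with a diazoketone on C3, which is cut at C4=C5 (metathesis), O–C9 (acetal), C6–C7 (Barbier) and C7–C11 (Baylis–Hillman).
2. Enabling feature: the ether oxygen bridges C3 and C10, and C10 is flanked by oxygen-bearing C9. C9 can therefore be the acetal carbon of a C8/C9 dioxolane bonded to that oxygen; a carbene at C10 then forms a five-membered oxonium ylide whose Stevens [1,2]-shift inserts C10 into the O–C9 bond.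
3. Forward: a C1–C4 allylic alcohol and an L-tartrate-derived dioxolanyl acetate (C7–C9) are joined at the acetal. Baylis–Hillman/Barbier chemistry adds C11–C13 and C5–C6 and closes the cis-lactone, and metathesis closes the eight-membered acetal. The key step expands it to nine atoms while closing the furanone ring and the ten-membered carbocycle; dehydrogenation, acetonide removal and methacrylation finish.
4. Stereochemistry: C8 from L-tartaric acid; C9 by trans addition to the dioxolanylium ion and retention in the shift; C7 and C6 from the chair Barbier transition state under allylic-strain control by C8. C3 comes from Corey–Bakshi–Shibata reduction, relays to C10 in the key step (cis bridge) and is then erased; ring size fixes the Z alkene.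

Key step: step 16

Remark: atoms are labelled C1–C15 as in the germacrane skeleton of the target and the labels are kept for all intermediates. The ring oxygen lies between C3 and C10, the lactone oxygen is on C6, C11–C13 are the lactone carbons on C7, the ester oxygen is on C8, the hydroxyl on C9, C14 is the methyl on C10 and C15 the methyl on C4.
Assumption: the [1,2]-shift of step 16 occurs with retention at the migrating acetal carbon C9; the trans-fused dioxolane would give the same C9 configuration in a stepwise recombination.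

**Route**

Step 1
Reactants: 1 3-(tert-butyldimethylsilyloxy)propanal; 2 isopropenylmagnesium bromide
Product: 3 rac-5-(tert-butyldimethylsilyloxy)-2-methylpent-1-en-3-ol
Conditions: THF, −78 → 0 °C; aq. NH4Cl
Reagents that add atoms: none
Why: Grignard 1,2-addition of the alkenylmagnesium reagent to the aldehyde gives the racemic allylic alcohol, whose configuration is set in step 3.

Step 2
Reactants: 3 rac-5-(tert-butyldimethylsilyloxy)-2-methylpent-1-en-3-ol
Product: 4 5-(tert-butyldimethylsilyloxy)-2-methylpent-1-en-3-one
Conditions: Dess–Martin periodinane, NaHCO3, CH2Cl2, 0 °C → rt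
Reagents that add atoms: none
Why: Dess–Martin oxidation of the secondary allylic alcohol to the enone runs under buffered neutral conditions that leave the primary silyl ether intact.

Step 3
Reactants: 4 5-(tert-butyldimethylsilyloxy)-2-methylpent-1-en-3-one
Product: 5 (R)-5-(tert-butyldimethylsilyloxy)-2-methylpent-1-en-3-ol
Conditions: (S)-2-methyl-CBS-oxazaborolidine [(S)-1-methyl-3,3-diphenyltetrahydro-1H,3H-pyrrolo[1,2-c][1,3,2]oxazaborole] (10 mol%), BH3·SMe2, THF, −30 °C; MeOH
Reagents that add atoms: none
Why: Corey–Bakshi–Shibata reduction, in which the isopropenyl group is the large substituent, so the (S)-oxazaborolidine should deliver hydride to give the (R)-carbinol (C3), the low temperature suppressing hydroboration of the alkene.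

Step 4
Reactants: 6 dimethyl (4R,5R)-2,2-dimethyl-1,3-dioxolane-4,5-dicarboxylate (from L-tartaric acid)
Product: 7 (4R,5R)-5-(methoxycarbonyl)-2,2-dimethyl-1,3-dioxolane-4-carboxylic acid
Conditions: KOH (1 equiv), MeOH, 0 °C → rt; then aq. HCl
Reagents that add atoms: potassium hydroxide, [K+].[OH-]
Why: Mono-saponification of the C2-symmetric diester should stop at the half ester because the carboxylate deactivates the molecule towards a second hydrolysis, and the trans-dioxolane stereocentres are untouched.

Step 5
Reactants: 7 (4R,5R)-5-(methoxycarbonyl)-2,2-dimethyl-1,3-dioxolane-4-carboxylic acid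
Product: 8 methyl (4R)-5-acetoxy-2,2-dimethyl-1,3-dioxolane-4-carboxylate (both C5 epimers)
Conditions: Pb(OAc)4, pyridine, THF, rt
Reagents that add atoms: lead tetraacetate, CC(=O)O[Pb](OC(C)=O)(OC(C)=O)OC(C)=O
Why: Oxidative decarboxylation of the α-alkoxy acid with Pb(OAc)4 passes through the dioxolan-4-yl radical and cation and traps acetate, turning the future C9 into an anomeric acetate whose configuration does not matter.

Step 6
Reactants: 5 (R)-5-(tert-butyldimethylsilyloxy)-2-methylpent-1-en-3-ol; 8 methyl (4R)-5-acetoxy-2,2-dimethyl-1,3-dioxolane-4-carboxylate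
Product: 9 methyl (4R,5R)-5-{[(3R)-5-(tert-butyldimethylsilyloxy)-2-methylpent-1-en-3-yl]oxy}-2,2-dimethyl-1,3-dioxolane-4-carboxylate (trans-dioxolane)
Conditions: Me3SiOTf (0.2 equiv), 4 Å molecular sieves, CH2Cl2, −78 → −40 °C
Reagents that add atoms: none
Why: Glycosylation-type acetal exchange in which the anomeric acetate ionizes to the 1,3-dioxolan-4-ylium ion and alcohol 5 attacks anti to the neighbouring ester group, setting C9 trans to the C8 substituent.

Step 7
Reactants: 9 methyl (4R,5R)-5-{[(3R)-5-(tert-butyldimethylsilyloxy)-2-methylpent-1-en-3-yl]oxy}-2,2-dimethyl-1,3-dioxolane-4-carboxylate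
Product: 10 (4S,5R)-5-{[(3R)-5-(tert-butyldimethylsilyloxy)-2-methylpent-1-en-3-yl]oxy}-2,2-dimethyl-1,3-dioxolane-4-carbaldehyde
Conditions: iBu2AlH (1.1 equiv), CH2Cl2, −78 °C; Rochelle salt
Reagents that add atoms: none
Why: Partial reduction of the α-alkoxy methyl ester with iBu2AlH at −78 °C stops at the aldehyde stage and leaves the silyl ether and both acetals untouched.

Step 8
Reactants: 10 (4S,5R)-5-{[(3R)-5-(tert-butyldimethylsilyloxy)-2-methylpent-1-en-3-yl]oxy}-2,2-dimethyl-1,3-dioxolane-4-carbaldehyde; 11 methyl acrylate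
Product: 12 methyl 2-{hydroxy[(4S,5R)-5-{[(3R)-5-(tert-butyldimethylsilyloxy)-2-methylpent-1-en-3-yl]oxy}-2,2-dimethyl-1,3-dioxolan-4-yl]methyl}acrylate (C7 epimers)
Conditions: DABCO (1 equiv), 1,4-dioxane–H2O (1:1), rt
Reagents that add atoms: none
Why: Morita–Baylis–Hillman reaction forms the C7–C11 bond; the new carbinol centre is removed in step 9 and any epimerization at C8 should return to the favoured trans-dioxolane.

Step 9
Reactants: 12 methyl 2-{hydroxy[(4S,5R)-5-{[(3R)-5-(tert-butyldimethylsilyloxy)-2-methylpent-1-en-3-yl]oxy}-2,2-dimethyl-1,3-dioxolan-4-yl]methyl}acrylate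
Product: 13 methyl (2Z)-2-(bromomethyl)-3-[(4S,5R)-5-{[(3R)-5-(tert-butyldimethylsilyloxy)-2-methylpent-1-en-3-yl]oxy}-2,2-dimethyl-1,3-dioxolan-4-yl]prop-2-enoate
Conditions: N-bromosuccinimide, Me2S, CH2Cl2, 0 °C → rt
Reagents that add atoms: N-bromosuccinimide, O=C1CCC(=O)N1Br
Why: SN2' displacement of the alkoxysulfonium derivative of the Baylis–Hillman alcohol by bromide gives the thermodynamically preferred (Z)-2-(bromomethyl)enoate under non-acidic conditions.

Step 10
Reactants: 13 methyl (2Z)-2-(bromomethyl)-3-[(4S,5R)-5-{[(3R)-5-(tert-butyldimethylsilyloxy)-2-methylpent-1-en-3-yl]oxy}-2,2-dimethyl-1,3-dioxolan-4-yl]prop-2-enoate; 14 acrolein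
Product: 16 (4S,5S)-4-[(4S,5R)-5-{[(3R)-5-(tert-butyldimethylsilyloxy)-2-methylpent-1-en-3-yl]oxy}-2,2-dimethyl-1,3-dioxolan-4-yl]-3-methylidene-5-vinyloxolan-2-one (cis-lactone; 6S,7S,8S), via syn-hydroxy ester 15 (not isolated)
Conditions: Zn dust, THF–sat. aq. NH4Cl, 0 °C → rt; then PPTS (cat.), benzene, 40 °C
Reagents that add atoms: none
Why: Barbier allylation through a closed chair transition state in which the (Z)-allylzinc adds through C7 to acrolein to give the syn C6/C7 adduct, the aldehyde approaching anti to the C8–C9 bond of the allylic stereocentre whose hydrogen lies in the alkene plane (allylic 1,3-strain), after which the cis-hydroxy ester lactonizes.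

Step 11
Reactants: 16 (4S,5S)-4-[(4S,5R)-5-{[(3R)-5-(tert-butyldimethylsilyloxy)-2-methylpent-1-en-3-yl]oxy}-2,2-dimethyl-1,3-dioxolan-4-yl]-3-methylidene-5-vinyloxolan-2-one
Product: 17 (3R,4Z,6S,7S,8S,9R)-eight-membered cyclic acetal (ring O–C3–C4=C5–C6–C7–C8–C9) with 8,9-O-isopropylidene, 6,12-lactone, 11(13)-methylene and a 2-(tert-butyldimethylsilyloxy)ethyl group on C3
Conditions: second-generation Grubbs catalyst (10 mol%), CH2Cl2 (0.002 M), reflux
Reagents that add atoms: none
Why: Ring-closing metathesis of the vinyl and isopropenyl groups closes the eight-membered cyclic acetal, whose ring size enforces the Z trisubstituted C4=C5 alkene, while the electron-poor 1,1-disubstituted methylene lactone is a spectator.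

Step 12
Reactants: 17 (3R,4Z,6S,7S,8S,9R)-eight-membered cyclic acetal with silyl ether side chain
Product: 18 (3R,4Z,6S,7S,8S,9R)-eight-membered cyclic acetal with a 2-hydroxyethyl group on C3
Conditions: HF·pyridine, pyridine, THF, 0 °C → rt
Reagents that add atoms: none
Why: Buffered fluoride cleavage of the primary silyl ether should spare the acetonide, the acetal and the base-sensitive methylene lactone.

Step 13
Reactants: 18 (3R,4Z,6S,7S,8S,9R)-eight-membered cyclic acetal with a 2-hydroxyethyl group on C3
Product: 19 (3R,4Z,6S,7S,8S,9R)-eight-membered cyclic acetal with a carboxymethyl group on C3 (C1 acid)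
Conditions: TEMPO (20 mol%), PhI(OAc)2, MeCN–pH 7 buffer, rt
Reagents that add atoms: water, O
Why: TEMPO/PhI(OAc)2 oxidation of the primary alcohol through the aldehyde hydrate gives the acid without touching the alkenes or acetals.

Step 14
Reactants: 19 C1 acid of the eight-membered cyclic acetal
Product: 20 C1 acid with the methylene lactone masked as the 11-(phenylsulfonylmethyl) lactone (C11 epimers)
Conditions: PhSO2Na, AcOH, DMF, rt
Reagents that add atoms: sodium benzenesulfinate, [Na+].[O-]S(=O)c1ccccc1
Why: Sulfa-Michael addition of benzenesulfinate masks the methylene lactone as a β-sulfonyl lactone so that it cannot undergo 1,3-dipolar cycloaddition with diazoethane in step 15; the new C11 centre is removed in step 17.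

Step 15
Reactants: 20 sulfone-masked C1 acid
Product: 22 (3R,4Z,6S,7S,8S,9R)-eight-membered cyclic acetal with a 3-diazo-2-oxobutyl group on C3 (α-diazo ketone), via mixed anhydride 21 (not isolated)
Conditions: iBuOCOCl, N-methylmorpholine, THF, −20 °C; then CH3CHN2, Et2O, −20 → 0 °C
Reagents that add atoms: isobutyl chloroformate, CC(C)COC(Cl)=O (atoms only in 21); diazoethane, CC=[N+]=[N-]
Why: Acylation of diazoethane by the mixed carbonic anhydride (Arndt–Eistert-type diazoketone synthesis) installs C10 and C14, the weak base and low temperature leaving the β-alkoxy acid and the β-sulfonyl lactone intact.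

Step 16
Reactants: 22 α-diazo ketone of the eight-membered cyclic acetal
Product: 24 (3R,4Z,6S,7S,8S,9R,10R)-3,10-epoxy-1-oxo ten-membered carbocycle (tetrahydrofuran-3-one bridged across C3/C10; nine-membered oxacycle O, C3–C10) with 8,9-O-isopropylidene and sulfone-masked 6,12-lactone, via oxonium ylide 23 (not isolated)
Conditions: Cu(hfacac)2 [copper bis(hexafluoroacetylacetonate)] (10 mol%), CH2Cl2 (0.005 M), reflux, slow addition of 22
Reagents that add atoms: none
Why: Copper-catalysed loss of N2 from 22 and capture of the carbene carbon C10 by the ring oxygen gives the bicyclic oxonium ylide 23, and a Stevens [1,2]-shift then moves the acetal carbon C9 from oxygen to C10, so that C10 is inserted into the O–C9 bond and the eight-membered ring becomes the nine-membered oxacycle. The closest known reaction type is the ring expansion of cyclic mixed acetals carrying a diazoketone side chain to oxygen-bridged carbocycles by oxonium ylide [1,2]-shift. The five-membered tetrahydrofuran-3-one ring closes by O–C10 bond formation at the metal carbene (five-membered ylide formation), and the ten-membered carbocycle closes by C9–C10 recombination of the radical pair or dioxolanylium/enolate pair inside the ylide. C10 is controlled by C3, because C9 can reach C10 only on the face of the five-membered ring that carries C4 (cis bridge), and C9 is controlled by the trans-fused dioxolane, which gives retention in a caged pair and the same trans result if C9 passes through the planar dioxolan-4-yl cation. The step needs ylide formation to win over cyclopropanation of the C4=C5 alkene and 1,2-hydride shift, and migration of C9 to win over allylic C3: the electrophilic Cu(hfacac)2 carbenoid and the five-membered geometry favour attack on oxygen, and only C9 carries a second oxygen and gives an unstrained product (shift of C3 would give a cyclobutanone).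

Step 17
Reactants: 24 ring-expanded tetrahydrofuran-3-one with sulfone-masked lactone
Product: 25 (3R,4Z,6S,7S,8S,9R,10R)-ring-expanded tetrahydrofuran-3-one with 11(13)-methylene-6,12-lactone and 8,9-O-isopropylidene
Conditions: DBU, CH2Cl2, 0 °C
Reagents that add atoms: none
Why: E1cB elimination of benzenesulfinate from the β-sulfonyl lactone regenerates the exocyclic methylene, and reversible enolization of the ketone towards C2 is harmless because ring opening at C3 can only reclose to the same cis-bridged isomer.

Step 18
Reactants: 25 ring-expanded tetrahydrofuran-3-one with methylene lactone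
Product: 27 (4Z,6S,7S,8S,9R,10R)-3(2H)-furanone with 8,9-O-isopropylidene (acetonide of the 8,9-diol of the target core), via silyl enol ether 26 (not isolated)
Conditions: Me3SiOTf, Et3N, CH2Cl2, 0 °C; then Pd(OAc)2, MeCN, rt
Reagents that add atoms: trimethylsilyl triflate, C[Si](C)(C)OS(=O)(=O)C(F)(F)F (atoms only in 26)
Why: Saegusa–Ito oxidation, in which quaternary C10 allows enol silylation only towards C2 and Pd(OAc)2 then removes the C3 hydrogen to give the 3(2H)-furanone, erasing the relay stereocentre at C3.

Step 19
Reactants: 27 3(2H)-furanone acetonide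
Product: 28 (4Z,6S,7R,8S,9R,10R)-8,9-dihydroxy-3,10-epoxy-1-oxogermacra-2,4,11(13)-trien-6,12-olide (diol)
Conditions: AcOH–H2O (4:1), 45 °C
Reagents that add atoms: none
Why: Acid-catalysed hydrolysis of the strained trans-fused isopropylidene ketal frees the C8/C9 diol, the furanone (a vinylogous ester) and the lactone being stable to aqueous acid.

Step 20
Reactants: 28 8,9-diol
Product: 29 target, the 8-O-methacrylate of 28 (CNP0252578.4)
Conditions: methacrylic anhydride, DMAP (cat.), Et3N, CH2Cl2, −20 °C
Reagents that add atoms: methacrylic anhydride, C=C(C)C(=O)OC(=O)C(C)=C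
Why: DMAP-catalysed acylation at low temperature should take place at the C8 hydroxyl because the C9 hydroxyl is neopentylic (next to quaternary C10) and much more hindered.

**Compound list**

1 | 3-(tert-butyldimethylsilyloxy)propanal | O=CCCO[Si](C)(C)C(C)(C)C | starting material
2 | isopropenylmagnesium bromide | C=C(C)[Mg]Br | starting material
3 | rac-5-(tert-butyldimethylsilyloxy)-2-methylpent-1-en-3-ol | C=C(C)C(O)CCO[Si](C)(C)C(C)(C)C | intermediate
4 | 5-(tert-butyldimethylsilyloxy)-2-methylpent-1-en-3-one | C=C(C)C(=O)CCO[Si](C)(C)C(C)(C)C | intermediate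
5 | (R)-5-(tert-butyldimethylsilyloxy)-2-methylpent-1-en-3-ol | C=C(C)[C@H](O)CCO[Si](C)(C)C(C)(C)C | intermediate
6 | dimethyl (4R,5R)-2,2-dimethyl-1,3-dioxolane-4,5-dicarboxylate | COC(=O)[C@@H]1OC(C)(C)O[C@H]1C(=O)OC | starting material
7 | (4R,5R)-5-(methoxycarbonyl)-2,2-dimethyl-1,3-dioxolane-4-carboxylic acid | COC(=O)[C@@H]1OC(C)(C)O[C@H]1C(=O)O | intermediate
8 | methyl (4R)-5-acetoxy-2,2-dimethyl-1,3-dioxolane-4-carboxylate (C5 epimers) | COC(=O)[C@@H]1OC(C)(C)OC1OC(C)=O | intermediate
9 | methyl (4R,5R)-5-{[(3R)-5-(tert-butyldimethylsilyloxy)-2-methylpent-1-en-3-yl]oxy}-2,2-dimethyl-1,3-dioxolane-4-carboxylate | COC(=O)[C@@H]1OC(C)(C)O[C@H]1O[C@H](CCO[Si](C)(C)C(C)(C)C)C(C)=C | intermediate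
10 | (4S,5R)-5-{[(3R)-5-(tert-butyldimethylsilyloxy)-2-methylpent-1-en-3-yl]oxy}-2,2-dimethyl-1,3-dioxolane-4-carbaldehyde | O=C[C@@H]1OC(C)(C)O[C@H]1O[C@H](CCO[Si](C)(C)C(C)(C)C)C(C)=C | intermediate
11 | methyl acrylate | C=CC(=O)OC | starting material
12 | Baylis–Hillman adduct, methyl 2-[hydroxy(dioxolanyl)methyl]acrylate (C7 epimers) | C=C(C(=O)OC)C(O)[C@@H]1OC(C)(C)O[C@H]1O[C@H](CCO[Si](C)(C)C(C)(C)C)C(C)=C | intermediate
13 | methyl (2Z)-2-(bromomethyl)-3-(dioxolanyl)prop-2-enoate | BrC/C(C(=O)OC)=C\[C@@H]1OC(C)(C)O[C@H]1O[C@H](CCO[Si](C)(C)C(C)(C)C)C(C)=C | intermediate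
14 | acrolein | C=CC=O | starting material
15 | syn-hydroxy ester (6S,7S,8S), not isolated | C=C[C@H](O)[C@H](C(=C)C(=O)OC)[C@@H]1OC(C)(C)O[C@H]1O[C@H](CCO[Si](C)(C)C(C)(C)C)C(C)=C | intermediate
16 | cis-lactone, (4S,5S)-4-(dioxolanyl)-3-methylidene-5-vinyloxolan-2-one | C=C[C@@H]1OC(=O)C(=C)[C@@H]1[C@@H]2OC(C)(C)O[C@H]2O[C@H](CCO[Si](C)(C)C(C)(C)C)C(C)=C | intermediate
17 | (3R,4Z,6S,7S,8S,9R)-eight-membered cyclic acetal, C3 side chain CH2CH2OSi(tBu)Me2 | CC1(C)O[C@H]2[C@H]3C(=C)C(=O)O[C@H]3/C=C(/C)[C@@H](CCO[Si](C)(C)C(C)(C)C)O[C@@H]2O1 | intermediate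
18 | eight-membered cyclic acetal, C3 side chain CH2CH2OH | CC1(C)O[C@H]2[C@H]3C(=C)C(=O)O[C@H]3/C=C(/C)[C@@H](CCO)O[C@@H]2O1 | intermediate
19 | eight-membered cyclic acetal, C3 side chain CH2CO2H | CC1(C)O[C@H]2[C@H]3C(=C)C(=O)O[C@H]3/C=C(/C)[C@@H](CC(=O)O)O[C@@H]2O1 | intermediate
20 | sulfone-masked acid (C11 epimers) | CC1(C)O[C@H]2[C@H]3C(CS(=O)(=O)c4ccccc4)C(=O)O[C@H]3/C=C(/C)[C@@H](CC(=O)O)O[C@@H]2O1 | intermediate
21 | isobutyl carbonic mixed anhydride of 20, not isolated | CC1(C)O[C@H]2[C@H]3C(CS(=O)(=O)c4ccccc4)C(=O)O[C@H]3/C=C(/C)[C@@H](CC(=O)OC(=O)OCC(C)C)O[C@@H]2O1 | intermediate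
22 | α-diazo ketone (3-diazo-2-oxobutyl on C3) | CC1(C)O[C@H]2[C@H]3C(CS(=O)(=O)c4ccccc4)C(=O)O[C@H]3/C=C(/C)[C@@H](CC(=O)C(C)=[N+]=[N-])O[C@@H]2O1 | intermediate
23 | bicyclic oxonium ylide, not isolated | CC1(C)O[C@H]2[C@H]3C(CS(=O)(=O)c4ccccc4)C(=O)O[C@H]3/C=C(/C)[C@H]5CC(=O)[C-](C)[O+]5[C@@H]2O1 | intermediate
24 | (3R,4Z,6S,7S,8S,9R,10R)-ring-expanded tetrahydrofuran-3-one, sulfone-masked lactone | CC1(C)O[C@H]2[C@H]3C(CS(=O)(=O)c4ccccc4)C(=O)O[C@H]3/C=C(/C)[C@H]5CC(=O)[C@](C)(O5)[C@@H]2O1 | intermediate
25 | ring-expanded tetrahydrofuran-3-one with methylene lactone | CC1(C)O[C@H]2[C@H]3C(=C)C(=O)O[C@H]3/C=C(/C)[C@H]4CC(=O)[C@](C)(O4)[C@@H]2O1 | intermediate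
26 | trimethylsilyl enol ether (C1=C2) of 25, not isolated | CC1(C)O[C@H]2[C@H]3C(=C)C(=O)O[C@H]3/C=C(/C)[C@H]4C=C(O[Si](C)(C)C)[C@](C)(O4)[C@@H]2O1 | intermediate
27 | 3(2H)-furanone 8,9-acetonide | CC1(C)O[C@H]2[C@H]3C(=C)C(=O)O[C@H]3/C=C(/C)C3=CC(=O)[C@](C)(O3)[C@@H]2O1 | intermediate
28 | 8,9-diol | O[C@H]1[C@H]2C(=C)C(=O)O[C@H]2/C=C(/C)C2=CC(=O)[C@](C)(O2)[C@@H]1O | intermediate
29 | target, 8-O-methacrylate (6S,7S,8S,9R,10R) | C=C(C)C(=O)O[C@H]1[C@H]2C(=C)C(=O)O[C@H]2/C=C(/C)C2=CC(=O)[C@](C)(O2)[C@@H]1O | target

**Step count and risks**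

Total step count: 20. Longest linear sequence: 18 steps (steps 1–3, then 6–20).

Steps most likely to fail:

1. Step 16. The copper carbene may be intercepted by the C4=C5 alkene (cyclopropanation) or undergo 1,2-hydride shift from C14 before the ring oxygen captures it. The ylide may also collapse by cleavage at allylic C3. Fallback, setting out from 22 and returning at 24, is a stepwise ionic insertion without a metal carbene. Treating 22 with catalytic HBF4·OEt2 in CH2Cl2–AcOH at −20 °C should protonate the diazo carbon and let the ring oxygen displace N2. The resulting trialkyloxonium ion should cleave at the O–C9 acetal bond and the dioxolanylium ion should be trapped by acetate, giving the ring-opened 2-methyltetrahydrofuran-3-one anomeric acetate F1 (known acid-promoted cyclization of alkoxy diazoketones with loss of the O-substituent). Me3SiOTf/Et3N should then give the more substituted C1=C10 silyl enol ether F2. Catalytic Me3SiOTf at high dilution should ionize the acetate again, and intramolecular Mukaiyama-type alkylation at C10, trans to C7 on the dioxolane and cis to C4 on the five-membered ring, should close the ten-membered ring to 24.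

2. Step 11. Ring closure may lose out to oligomerization or catalyst decay, because an eight-membered ring with a trisubstituted alkene must form between two hindered alkenes in a substrate that already carries two five-membered rings. Fallback, setting out from 13 and returning at 17, closes the ring before the lactone. The Barbier addition would be quenched cold and the syn-hydroxy ester 15 isolated. Metathesis with the second-generation Grubbs catalyst on this more flexible diene, with a free allylic hydroxyl and a spectator acrylate, should give the eight-membered hydroxy ester F3. Lactonization with PPTS in benzene should then give 17.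

3. Step 10. Facial discrimination by the C8 stereocentre may be poor in the loose zinc transition state in a partly aqueous medium, and the allylzinc may lose its Z geometry, eroding the syn C6/C7 selectivity. Fallback, setting out from 13 and returning at 16, changes the nucleophile class. Borylation of 13 with B2pin2, KOAc and catalytic Pd2(dba)3 should give the (Z)-2-(methoxycarbonyl)allyl pinacol boronate F4. Thermal allylboration of acrolein in toluene through a compact boron-centred chair transition state, with retention of the alkene geometry, should give the syn adduct, which lactonizes in the flask to 16.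

Further compounds
F1 | step 16 | ring-opened 2-methyltetrahydrofuran-3-one with anomeric acetate at C9 (C9 and C10 epimers) | CC(=O)OC1OC(C)(C)O[C@H]1[C@H]2C(CS(=O)(=O)c3ccccc3)C(=O)O[C@H]2/C=C(/C)[C@H]4CC(=O)C(C)O4
F2 | step 16 | trimethylsilyl enol ether (C1=C10) of F1 | CC(=O)OC1OC(C)(C)O[C@H]1[C@H]2C(CS(=O)(=O)c3ccccc3)C(=O)O[C@H]2/C=C(/C)[C@H]4CC(O[Si](C)(C)C)=C(C)O4
F3 | step 11 | eight-membered cyclic acetal with free C6 hydroxyl and methyl acrylate unit on C7 | CC1(C)O[C@H]2[C@@H](C(=C)C(=O)OC)[C@@H](O)/C=C(/C)[C@@H](CCO[Si](C)(C)C(C)(C)C)O[C@@H]2O1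
F4 | step 10 | (Z)-2-(methoxycarbonyl)allyl pinacol boronate corresponding to 13 | CC1(C)OB(OC1(C)C)C/C(C(=O)OC)=C\[C@@H]2OC(C)(C)O[C@H]2O[C@H](CCO[Si](C)(C)C(C)(C)C)C(C)=C
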